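**Assumptions**
- The target SMILES has no stereocentre and no stereogenic double bond, so the compound is achiral and the route delivers this one structure.
- Numbers are given to starting materials, intermediates and products; auxiliary reagents appear by name and SMILES on their own line.

**Retrosynthetic overview**
1. Target 12 comes from 11 by removing one benzyl ether; 11 is cut at the depside ester C(=O)–O bond into haematommic acid 5 (ring A) and hydroquinone monoether 9 (ring B).
2. 5 comes from orsellinic acid 1 by benzyl ester formation, formylation at C3 and ester hydrogenolysis.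
3. 9 comes from methyl β-orcinolcarboxylate 6 by 4-O-benzylation and para-hydroxylation at C5.
4. No ring is built: ring A is bought in 1 and ring B in 6, and the two are joined in the penultimate step.

**Route**

Step 1
Reactants: 1 orsellinic acid (2,4-dihydroxy-6-methylbenzoic acid)
Product: 2 benzyl 2,4-dihydroxy-6-methylbenzoate
Conditions: BnBr (1.05 equiv), KHCO3 (1.2 equiv), DMF, rt, 16 h
Reagents that add atoms: benzyl bromide, BrCc1ccccc1
Why: SN2 O-alkylation of the carboxylate, since KHCO3 deprotonates only the acid and not the phenols, and room temperature avoids decarboxylation.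

Step 2
Reactants: 2 benzyl 2,4-dihydroxy-6-methylbenzoate
Product: 4 benzyl 3-formyl-2,4-dihydroxy-6-methylbenzoate, via α-chloro ether 3 (not isolated)
Conditions: Cl2CHOMe (1.5 equiv), TiCl4 (2.5 equiv), CH2Cl2, −20 → 0 °C, 1.5 h; then 1 M HCl, 0 °C → rt; chromatography to remove the minor 5-formyl isomer
Reagents that add atoms: dichloromethyl methyl ether, COC(Cl)Cl; water, O
Why: Rieche formylation, in which titanium bound to the phenol and salicylate oxygens directs the electrophile to C3 (ortho to both hydroxyls), and α-chloro ether 3 is hydrolysed to the aldehyde on acidic work-up; no stereocentre remains.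

Step 3
Reactants: 4 benzyl 3-formyl-2,4-dihydroxy-6-methylbenzoate
Product: 5 haematommic acid (3-formyl-2,4-dihydroxy-6-methylbenzoic acid)
Conditions: H2 (1 atm), 10% Pd/C, EtOAc, rt, stopped after 1 equiv H2 (about 30 min)
Reagents that add atoms: none
Why: Hydrogenolysis of the benzyl ester is much faster than reduction of the doubly hydrogen-bonded aryl aldehyde, and it frees the hindered, decarboxylation-prone acid without base or heat.

Step 4
Reactants: 6 methyl β-orcinolcarboxylate (methyl 2,4-dihydroxy-3,6-dimethylbenzoate)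
Product: 7 methyl 4-(benzyloxy)-2-hydroxy-3,6-dimethylbenzoate
Conditions: BnBr (1.1 equiv), K2CO3 (1.5 equiv), acetone, reflux, 12 h
Reagents that add atoms: benzyl bromide, BrCc1ccccc1
Why: Williamson ether synthesis, selective for the 4-hydroxyl because the 2-hydroxyl is hydrogen-bonded to the ester carbonyl and flanked on both sides.

Step 5
Reactants: 7 methyl 4-(benzyloxy)-2-hydroxy-3,6-dimethylbenzoate
Product: 9 methyl 4-(benzyloxy)-2,5-dihydroxy-3,6-dimethylbenzoate, via potassium aryl sulfate 8 (not isolated)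
Conditions: K2S2O8 (1.2 equiv, portionwise), 2 M aq KOH, pyridine, 5 → 20 °C, 36 h; HCl to pH 4, Et2O wash (recovers 7); then 2 M HCl, 80 °C, 30 min, N2
Reagents that add atoms: potassium peroxodisulfate (K2S2O8), [K+].[K+].[O-]S(=O)(=O)OOS(=O)(=O)[O-]
Why: Elbs persulfate oxidation, in which the phenoxide of 7 attacks the peroxide oxygen through its para carbon C5 (the only free ring position) to give aryl sulfate 8, and acid hydrolysis with S–O cleavage frees the phenol while the hindered methyl ester and the benzyl ether survive.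

Step 6
Reactants: 5 haematommic acid (3-formyl-2,4-dihydroxy-6-methylbenzoic acid); 9 methyl 4-(benzyloxy)-2,5-dihydroxy-3,6-dimethylbenzoate
Product: 11 methyl 4-(benzyloxy)-5-[(3-formyl-2,4-dihydroxy-6-methylbenzoyl)oxy]-2-hydroxy-3,6-dimethylbenzoate, via mixed trifluoroacetic anhydride 10 (not isolated)
Conditions: (CF3CO)2O (4 equiv), dry toluene, rt, 4 h, N2
Reagents that add atoms: none
Why: Trifluoroacetic anhydride-mediated depside esterification through the aroyl trifluoroacetate, in which only the 5-hydroxyl of 9 is acylated because the 2-hydroxyl of 9 and both hydroxyls of 5 are held in hydrogen bonds to neighbouring carbonyls.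

Step 7
Reactants: 11 methyl 4-(benzyloxy)-5-[(3-formyl-2,4-dihydroxy-6-methylbenzoyl)oxy]-2-hydroxy-3,6-dimethylbenzoate
Product: 12 methyl 5-[(3-formyl-2,4-dihydroxy-6-methylbenzoyl)oxy]-2,4-dihydroxy-3,6-dimethylbenzoate
Conditions: H2 (1 atm), 10% Pd/C, EtOAc, rt, stopped after 1 equiv H2
Reagents that add atoms: none
Why: Hydrogenolysis of the aryl benzyl ether under neutral conditions is faster than reduction of the chelated aldehyde, leaves both esters intact, and avoids base that could move the aroyl group from O5 to O4; no stereocentre is involved.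

**Compound list**
1 | orsellinic acid (2,4-dihydroxy-6-methylbenzoic acid) | Cc1cc(O)cc(O)c1C(=O)O | starting material
2 | benzyl 2,4-dihydroxy-6-methylbenzoate | Cc1cc(O)cc(O)c1C(=O)OCc1ccccc1 | intermediate
3 | α-chloro ether, benzyl 3-[chloro(methoxy)methyl]-2,4-dihydroxy-6-methylbenzoate (not isolated) | Cc1cc(O)c(C(Cl)OC)c(O)c1C(=O)OCc1ccccc1 | intermediate
4 | benzyl 3-formyl-2,4-dihydroxy-6-methylbenzoate (benzyl haematommate) | Cc1cc(O)c(C=O)c(O)c1C(=O)OCc1ccccc1 | intermediate
5 | haematommic acid (3-formyl-2,4-dihydroxy-6-methylbenzoic acid) | Cc1cc(O)c(C=O)c(O)c1C(=O)O | intermediate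
6 | methyl β-orcinolcarboxylate (methyl 2,4-dihydroxy-3,6-dimethylbenzoate) | COC(=O)c1c(C)cc(O)c(C)c1O | starting material
7 | methyl 4-(benzyloxy)-2-hydroxy-3,6-dimethylbenzoate | COC(=O)c1c(C)cc(OCc2ccccc2)c(C)c1O | intermediate
8 | potassium 2-(benzyloxy)-4-hydroxy-5-(methoxycarbonyl)-3,6-dimethylphenyl sulfate (not isolated) | COC(=O)c1c(C)c(OS(=O)(=O)[O-])c(OCc2ccccc2)c(C)c1O.[K+] | intermediate
9 | methyl 4-(benzyloxy)-2,5-dihydroxy-3,6-dimethylbenzoate | COC(=O)c1c(C)c(O)c(OCc2ccccc2)c(C)c1O | intermediate
10 | 3-formyl-2,4-dihydroxy-6-methylbenzoic trifluoroacetic anhydride (not isolated) | Cc1cc(O)c(C=O)c(O)c1C(=O)OC(=O)C(F)(F)F | intermediate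
11 | methyl 4-(benzyloxy)-5-[(3-formyl-2,4-dihydroxy-6-methylbenzoyl)oxy]-2-hydroxy-3,6-dimethylbenzoate | COC(=O)c1c(C)c(OC(=O)c2c(C)cc(O)c(C=O)c2O)c(OCc2ccccc2)c(C)c1O | intermediate
12 | methyl 5-[(3-formyl-2,4-dihydroxy-6-methylbenzoyl)oxy]-2,4-dihydroxy-3,6-dimethylbenzoate | COC(=O)c1c(C)c(OC(=O)c2c(C)cc(O)c(C=O)c2O)c(O)c(C)c1O | target

**Step count and risks**
Total steps: 7 (convergent). Longest linear sequence: 5 steps (1, 2, 3, 6, 7); the ring B branch is 4 steps (4, 5, 6, 7).

The three steps most likely to fail: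

Step 2 (C3 against C5 formylation, and survival of the benzyl ester under TiCl4). The fallback sets out from 2 and comes back at 5. NBS (1.0 equiv, MeCN, 0 °C) brominates the competing position, which is the usual site of halogenation in orsellinates, and gives benzyl 5-bromo-2,4-dihydroxy-6-methylbenzoate F1. The same Rieche formylation (Cl2CHOMe, TiCl4, CH2Cl2, then 1 M HCl) can now only reach C3; it passes through the α-chloro ether benzyl 5-bromo-3-[chloro(methoxy)methyl]-2,4-dihydroxy-6-methylbenzoate F2 (not isolated) and gives benzyl 5-bromo-3-formyl-2,4-dihydroxy-6-methylbenzoate F3. Hydrogenolysis (H2 1 atm, 10% Pd/C, NaOAc, EtOAc–MeOH) then removes the benzyl ester and the bromine in one operation and gives 5.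

Step 5 (Elbs oxidation; typically low conversion, and 9 is an air-sensitive hydroquinone). The fallback sets out from 7 and comes back at 9. Vilsmeier–Haack formylation (POCl3, DMF, 0 → 70 °C) at the same free position gives the iminium salt N-{[2-(benzyloxy)-4-hydroxy-5-(methoxycarbonyl)-3,6-dimethylphenyl]methylidene}-N-methylmethanaminium chloride F4 (not isolated). Aqueous NaOAc hydrolyses it to methyl 4-(benzyloxy)-5-formyl-2-hydroxy-3,6-dimethylbenzoate F5. Dakin oxidation (30% aq H2O2, H3BO3, cat. H2SO4, THF, rt) of this aldehyde, which is para to the free hydroxyl, gives the aryl formate methyl 4-(benzyloxy)-5-(formyloxy)-2-hydroxy-3,6-dimethylbenzoate F6 (not isolated), which is hydrolysed in the flask to 9.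

Step 6 (esterification of a doubly ortho-substituted phenol with a doubly ortho-substituted, unprotected hydroxy acid). The fallback sets out from 5 and comes back at 11, with 9 used unchanged. Acetone, (CF3CO)2O and CF3CO2H (0 °C → rt) turn 5 into the acetonide 7-hydroxy-2,2,5-trimethyl-4-oxo-4H-1,3-benzodioxine-8-carbaldehyde F7. Irradiation at 300 nm in CH2Cl2 in the presence of 9 expels acetone and gives the quinoketene 2-hydroxy-4-methyl-6-oxo-5-(oxomethylidene)cyclohexa-1,3-diene-1-carbaldehyde F8 (not isolated). The free 5-hydroxyl of 9 adds to this ketene under neutral conditions and gives 11.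

**Further compounds**
F1 | step 2 | benzyl 5-bromo-2,4-dihydroxy-6-methylbenzoate | Cc1c(Br)c(O)cc(O)c1C(=O)OCc1ccccc1
F2 | step 2 | benzyl 5-bromo-3-[chloro(methoxy)methyl]-2,4-dihydroxy-6-methylbenzoate | Cc1c(Br)c(O)c(C(Cl)OC)c(O)c1C(=O)OCc1ccccc1
F3 | step 2 | benzyl 5-bromo-3-formyl-2,4-dihydroxy-6-methylbenzoate | Cc1c(Br)c(O)c(C=O)c(O)c1C(=O)OCc1ccccc1
F4 | step 5 | N-{[2-(benzyloxy)-4-hydroxy-5-(methoxycarbonyl)-3,6-dimethylphenyl]methylidene}-N-methylmethanaminium chloride | COC(=O)c1c(C)c(C=[N+](C)C)c(OCc2ccccc2)c(C)c1O.[Cl-]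
F5 | step 5 | methyl 4-(benzyloxy)-5-formyl-2-hydroxy-3,6-dimethylbenzoate | COC(=O)c1c(C)c(C=O)c(OCc2ccccc2)c(C)c1O
F6 | step 5 | methyl 4-(benzyloxy)-5-(formyloxy)-2-hydroxy-3,6-dimethylbenzoate | COC(=O)c1c(C)c(OC=O)c(OCc2ccccc2)c(C)c1O
F7 | step 6 | 7-hydroxy-2,2,5-trimethyl-4-oxo-4H-1,3-benzodioxine-8-carbaldehyde | Cc1cc(O)c(C=O)c2OC(C)(C)OC(=O)c12
F8 | step 6 | 2-hydroxy-4-methyl-6-oxo-5-(oxomethylidene)cyclohexa-1,3-diene-1-carbaldehyde | O=C=C1C(=O)C(C=O)=C(O)C=C1C
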